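**Strategy.** The target is cut at the C4–C8 bond into two (2S)-flavanones made by asymmetric conjugate addition. The lower flavanone is ring-contracted to a 2,3-trans-2-aryl-2,3-dihydrobenzofuran-3-methanol. The key step exploits the electron-rich lower phloroglucinol ring (ring D): its ipso carbon (later C4a) shifts from C3 to the exocyclic CH2 (later C4) through a phenonium ion while water enters at C3, so the dihydrofuran becomes the lower pyran ring F (O1–C2–C3–C4–C4a–C8a) and the 3-OH is set trans to the 2-aryl group in one operation. Acid-mediated coupling with a flavan-3,4-diol, then oxidation and bulky-hydride reduction at both C3 atoms, gives the all-cis target after hydrogenolysis.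

Key step: step 5

Assumption: in steps 2 and 7 the (R)-configured pyridine–oxazoline ligand is taken to deliver the aryl group to the face that gives the (2S)-flavanone, by analogy with the sense known for cyclic enones; should the sense be the opposite, the (S)-ligand is used.

**Route**

Step 1
Reactants: 1 5,7-dihydroxy-4H-chromen-4-one
Product: 2 5,7-bis(benzyloxy)-4H-chromen-4-one
Conditions: BnBr (2.6 equiv), K2CO3, Bu4NI (cat.), DMF, 80 °C
Reagents that add atoms: benzyl bromide BrCc1ccccc1
Why: Williamson ether synthesis; the hydrogen-bonded 5-OH should be benzylated at the elevated temperature, and no stereocentre is formed.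

Step 2
Reactants: 2 5,7-bis(benzyloxy)-4H-chromen-4-one; 3 [3,4-bis(benzyloxy)phenyl]boronic acid (2 equiv)
Product: 4 (2S)-5,7-bis(benzyloxy)-2-[3,4-bis(benzyloxy)phenyl]-2,3-dihydro-4H-chromen-4-one
Conditions: Pd(OCOCF3)2 (5 mol %), (R)-4-tert-butyl-2-(pyridin-2-yl)-4,5-dihydrooxazole (6 mol %), NH4PF6 (30 mol %), H2O (5 equiv), ClCH2CH2Cl, 60 °C
Reagents that add atoms: none
Why: Palladium-catalysed asymmetric conjugate addition of an arylboronic acid to a chromone; the chiral pyridine–oxazoline ligand on the cationic aryl-palladium species selects the face of C2, and the base-free medium should prevent opening of the flavanone to the chalcone, which would racemise C2.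

Step 3
Reactants: 4 (2S)-5,7-bis(benzyloxy)-2-[3,4-bis(benzyloxy)phenyl]-2,3-dihydro-4H-chromen-4-one
Product: 6 methyl (2S,3S)-4,6-bis(benzyloxy)-2-[3,4-bis(benzyloxy)phenyl]-2,3-dihydro-1-benzofuran-3-carboxylate (2,3-trans), via methyl enol ether 5 (not isolated)
Conditions: HC(OMe)3, H2SO4 (cat.), PhI(OAc)2 (1.2 equiv), 20 °C; aq. NaHCO3
Reagents that add atoms: trimethyl orthoformate COC(OC)OC; water O
Why: Hypervalent-iodine oxidative ring contraction of a flavanone: the trivalent iodine electrophile attacks C3 of enol ether 5 anti to the 2-aryl group, then carbon C4a of the benzo ring shifts from C4 to C3 with loss of iodobenzene while C4 becomes the ester carbon; C2 is not touched and the new C3 centre should come out trans to the aryl group.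

Step 4
Reactants: 6 methyl (2S,3S)-4,6-bis(benzyloxy)-2-[3,4-bis(benzyloxy)phenyl]-2,3-dihydro-1-benzofuran-3-carboxylate
Product: 7 [(2S,3R)-4,6-bis(benzyloxy)-2-[3,4-bis(benzyloxy)phenyl]-2,3-dihydro-1-benzofuran-3-yl]methanol (2,3-trans)
Conditions: LiAlH4, THF, 0 °C
Reagents that add atoms: none
Why: Hydride reduction of the ester to the primary alcohol; reduction should be faster than enolisation, so neither C2 nor C3 is disturbed and no new stereocentre is formed.

Step 5
Reactants: 7 [(2S,3R)-4,6-bis(benzyloxy)-2-[3,4-bis(benzyloxy)phenyl]-2,3-dihydro-1-benzofuran-3-yl]methanol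
Product: 9 (2R,3S)-5,7-bis(benzyloxy)-2-[3,4-bis(benzyloxy)phenyl]chroman-3-ol (5,7,3',4'-tetra-O-benzylcatechin), via primary methanesulfonate 8 (not isolated)
Conditions: Ms2O, 2,6-lutidine, CH2Cl2, −20 °C; then (CF3)2CHOH–H2O 4:1, 2,6-lutidine, 25–40 °C
Reagents that add atoms: methanesulfonic anhydride CS(=O)(=O)OS(C)(=O)=O (mesyl group, carried only by 8); water O
Why: Ionisation of 8 in the cation-stabilising fluoro alcohol should be assisted by the ipso carbon of the 2,4,6-trioxygenated ring (Ar1-3 participation, a 3-exo-tet closure to a spiro[2.5]octadienyl phenonium ion bridging C3 and the CH2 group). Water then opens this cyclopropane at the secondary carbon C3 from the face opposite to the bridging carbon, so the C3–C(ipso) bond is exchanged for C3–OH with inversion, the aryl carbon ends on the former CH2, and the dihydrofuran ring O1–C2–C3–C3a–C7a becomes the pyran ring O1–C2–C3–C4–C4a–C8a. The closest known reaction type is the neophyl-type (Wagner–Meerwein) phenonium rearrangement with ring expansion, as in the solvolysis of indan-1-ylmethyl sulfonates to 2-tetralyl products; it is the reverse sense of the aryl shift of step 3. The new C3 stereocentre is fixed by the C3 configuration of 7 (stereospecific 1,2-shift, trans-7 giving the 2,3-trans alcohol, 3S), and C2 is untouched. The step needs opening at C3 and not at CH2 (secured by the strain of the cyclopropane fused to the five-membered ring and by secondary against primary carbon) and aryl shift in place of hydride shift (secured by the very electron-rich migrating ring); the buffer should keep the benzylic C2–O1 ether intact.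

Step 6
Reactants: 10 7-hydroxy-4H-chromen-4-one
Product: 11 7-(benzyloxy)-4H-chromen-4-one
Conditions: BnBr (1.2 equiv), K2CO3, acetone, reflux
Reagents that add atoms: benzyl bromide BrCc1ccccc1
Why: Williamson ether synthesis on the acidic 7-OH; no stereocentre is formed.

Step 7
Reactants: 11 7-(benzyloxy)-4H-chromen-4-one; 12 [4-(benzyloxy)phenyl]boronic acid (2 equiv)
Product: 13 (2S)-7-(benzyloxy)-2-[4-(benzyloxy)phenyl]-2,3-dihydro-4H-chromen-4-one
Conditions: Pd(OCOCF3)2 (5 mol %), (R)-4-tert-butyl-2-(pyridin-2-yl)-4,5-dihydrooxazole (6 mol %), NH4PF6 (30 mol %), H2O (5 equiv), ClCH2CH2Cl, 60 °C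
Reagents that add atoms: none
Why: The same palladium-catalysed asymmetric conjugate addition as in step 2; the ligand sets C2, and the base-free medium should avoid racemisation through the chalcone.

Step 8
Reactants: 13 (2S)-7-(benzyloxy)-2-[4-(benzyloxy)phenyl]-2,3-dihydro-4H-chromen-4-one
Product: 16 (2R,3R)-7-(benzyloxy)-2-[4-(benzyloxy)phenyl]-3-hydroxy-2,3-dihydro-4H-chromen-4-one (2,3-trans), via trimethylsilyl enol ether 14 (not isolated), via 3-silyloxy ketone 15 (not isolated)
Conditions: TMSOTf, Et3N, CH2Cl2, 0 °C; mCPBA, CH2Cl2, −20 °C; 1 M HCl, THF, 0 °C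
Reagents that add atoms: trimethylsilyl trifluoromethanesulfonate C[Si](C)(C)OS(=O)(=O)C(F)(F)F (silyl group, carried only by 14 and 15); 3-chloroperoxybenzoic acid OOC(=O)c1cccc(Cl)c1
Why: Rubottom oxidation: soft enolisation avoids the enolate that would open the pyranone ring, the peracid should attack C3 anti to the 2-aryl group, and silyl migration gives the 2,3-trans silyloxy ketone, which is also the stable C3 epimer.

Step 9
Reactants: 16 (2R,3R)-7-(benzyloxy)-2-[4-(benzyloxy)phenyl]-3-hydroxy-2,3-dihydro-4H-chromen-4-one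
Product: 17 (2R,3S,4R)-7-(benzyloxy)-2-[4-(benzyloxy)phenyl]chroman-3,4-diol (2,3-trans-3,4-trans)
Conditions: NaBH4, THF–MeOH, 0 °C
Reagents that add atoms: none
Why: Borohydride reduction of the dihydroflavonol; axial hydride delivery should give mainly the equatorial 4-OH, and the C4 configuration does not matter because C4 is ionised in step 10.

Step 10
Reactants: 17 (2R,3S,4R)-7-(benzyloxy)-2-[4-(benzyloxy)phenyl]chroman-3,4-diol; 9 (2R,3S)-5,7-bis(benzyloxy)-2-[3,4-bis(benzyloxy)phenyl]chroman-3-ol (3 equiv)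
Product: 18 (2R,3S,4S)-7-(benzyloxy)-2-[4-(benzyloxy)phenyl]-4-[(2R,3S)-5,7-bis(benzyloxy)-2-[3,4-bis(benzyloxy)phenyl]-3-hydroxychroman-8-yl]chroman-3-ol
Conditions: TMSOTf (0.2 equiv), 4 Å MS, CH2Cl2, −78 → −30 °C; Et3N quench
Reagents that add atoms: none
Why: Biomimetic interflavanyl coupling (Friedel–Crafts alkylation): acid ionises the 4-OH, which leaves as water, to the benzylic C4 cation stabilised by O1 and the 7-benzyloxy group, and C8 of the phloroglucinol ring of 9 (less hindered than C6) should attack anti to the equatorial 3-OH, giving the 3,4-trans (4α) bond with the 2-aryl and 4-aryl groups cis; the excess of 9 suppresses oligomers.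

Step 11
Reactants: 18 hexa-O-benzyl (4α→8)-dimer
Product: 19 (2R,4S)-7-(benzyloxy)-2-[4-(benzyloxy)phenyl]-4-[(2R)-5,7-bis(benzyloxy)-2-[3,4-bis(benzyloxy)phenyl]-3-oxochroman-8-yl]chroman-3-one
Conditions: Dess–Martin periodinane (3 equiv), CH2Cl2, 0 → 20 °C
Reagents that add atoms: none
Why: Dess–Martin oxidation of both secondary alcohols under non-basic conditions; the upper ketone already has its two flanking aryl groups cis-diequatorial, so enolisation has no driving force to erode C2 or C4, and 2-aryl-chroman-3-ones of the lower type should keep C2 under these conditions.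

Step 12
Reactants: 19 the bis-3-ketone
Product: 20 (2R,3R,4S)-7-(benzyloxy)-2-[4-(benzyloxy)phenyl]-4-[(2R,3R)-5,7-bis(benzyloxy)-2-[3,4-bis(benzyloxy)phenyl]-3-hydroxychroman-8-yl]chroman-3-ol
Conditions: LiBH(s-Bu)3 (4 equiv), LiBr, THF, −78 °C
Reagents that add atoms: none
Why: Substrate-controlled reduction with a bulky hydride: LiBH(s-Bu)3 should attack each ketone from the equatorial direction and give the axial alcohols, that is 2,3-cis in the lower ring (the catechin-to-epicatechin type of inversion) and 2,3-cis-3,4-cis in the upper ring.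

Step 13
Reactants: 20 hexa-O-benzyl derivative of the target
Product: 21 (2R,3R,4S)-2-(4-hydroxyphenyl)-4-[(2R,3R)-2-(3,4-dihydroxyphenyl)-3,5,7-trihydroxychroman-8-yl]chroman-3,7-diol (the target)
Conditions: H2 (1 atm), Pd(OH)2/C, THF–MeOH–H2O, 20 °C
Reagents that add atoms: none
Why: Hydrogenolysis of the six benzyl ethers under neutral conditions; the interflavanyl bond of the 5-deoxy upper unit and the benzylic C2–O1 bonds should survive, and no stereocentre is touched.

**Compound list**

1 | 5,7-dihydroxy-4H-chromen-4-one | O=c1ccoc2cc(O)cc(O)c12 | starting material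
2 | 5,7-bis(benzyloxy)-4H-chromen-4-one | O=c1ccoc2cc(OCc3ccccc3)cc(OCc3ccccc3)c12 | intermediate
3 | [3,4-bis(benzyloxy)phenyl]boronic acid | OB(O)c1ccc(OCc2ccccc2)c(OCc2ccccc2)c1 | starting material
4 | (2S)-5,7-bis(benzyloxy)-2-[3,4-bis(benzyloxy)phenyl]-2,3-dihydro-4H-chromen-4-one | c1(OCc2ccccc2)cc(OCc2ccccc2)c2c(c1)O[C@H](c1ccc(OCc3ccccc3)c(OCc3ccccc3)c1)CC2=O | intermediate
5 | (2S)-5,7-bis(benzyloxy)-2-[3,4-bis(benzyloxy)phenyl]-4-methoxy-2H-chromene | c1(OCc2ccccc2)cc(OCc2ccccc2)c2c(c1)O[C@H](c1ccc(OCc3ccccc3)c(OCc3ccccc3)c1)C=C2OC | intermediate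
6 | methyl (2S,3S)-4,6-bis(benzyloxy)-2-[3,4-bis(benzyloxy)phenyl]-2,3-dihydro-1-benzofuran-3-carboxylate | c1(OCc2ccccc2)cc(OCc2ccccc2)c2c(c1)O[C@H](c1ccc(OCc3ccccc3)c(OCc3ccccc3)c1)[C@H]2C(=O)OC | intermediate
7 | [(2S,3R)-4,6-bis(benzyloxy)-2-[3,4-bis(benzyloxy)phenyl]-2,3-dihydro-1-benzofuran-3-yl]methanol | c1(OCc2ccccc2)cc(OCc2ccccc2)c2c(c1)O[C@H](c1ccc(OCc3ccccc3)c(OCc3ccccc3)c1)[C@H]2CO | intermediate
8 | [(2S,3R)-4,6-bis(benzyloxy)-2-[3,4-bis(benzyloxy)phenyl]-2,3-dihydro-1-benzofuran-3-yl]methyl methanesulfonate | c1(OCc2ccccc2)cc(OCc2ccccc2)c2c(c1)O[C@H](c1ccc(OCc3ccccc3)c(OCc3ccccc3)c1)[C@H]2COS(C)(=O)=O | intermediate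
9 | (2R,3S)-5,7-bis(benzyloxy)-2-[3,4-bis(benzyloxy)phenyl]chroman-3-ol | c1(OCc2ccccc2)cc(OCc2ccccc2)c2c(c1)O[C@H](c1ccc(OCc3ccccc3)c(OCc3ccccc3)c1)[C@@H](O)C2 | intermediate
10 | 7-hydroxy-4H-chromen-4-one | O=c1ccoc2cc(O)ccc12 | starting material
11 | 7-(benzyloxy)-4H-chromen-4-one | O=c1ccoc2cc(OCc3ccccc3)ccc12 | intermediate
12 | [4-(benzyloxy)phenyl]boronic acid | OB(O)c1ccc(OCc2ccccc2)cc1 | starting material
13 | (2S)-7-(benzyloxy)-2-[4-(benzyloxy)phenyl]-2,3-dihydro-4H-chromen-4-one | c1(OCc2ccccc2)ccc2c(c1)O[C@H](c1ccc(OCc3ccccc3)cc1)CC2=O | intermediate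
14 | (2S)-7-(benzyloxy)-2-[4-(benzyloxy)phenyl]-4-(trimethylsilyloxy)-2H-chromene | c1(OCc2ccccc2)ccc2c(c1)O[C@H](c1ccc(OCc3ccccc3)cc1)C=C2O[Si](C)(C)C | intermediate
15 | (2R,3R)-7-(benzyloxy)-2-[4-(benzyloxy)phenyl]-3-(trimethylsilyloxy)-2,3-dihydro-4H-chromen-4-one | c1(OCc2ccccc2)ccc2c(c1)O[C@H](c1ccc(OCc3ccccc3)cc1)[C@@H](O[Si](C)(C)C)C2=O | intermediate
16 | (2R,3R)-7-(benzyloxy)-2-[4-(benzyloxy)phenyl]-3-hydroxy-2,3-dihydro-4H-chromen-4-one | c1(OCc2ccccc2)ccc2c(c1)O[C@H](c1ccc(OCc3ccccc3)cc1)[C@@H](O)C2=O | intermediate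
17 | (2R,3S,4R)-7-(benzyloxy)-2-[4-(benzyloxy)phenyl]chroman-3,4-diol | c1(OCc2ccccc2)ccc2c(c1)O[C@H](c1ccc(OCc3ccccc3)cc1)[C@@H](O)[C@@H]2O | intermediate
18 | hexa-O-benzyl (4α→8)-dimer, upper unit (2R,3S,4S), lower unit (2R,3S) | O(Cc1ccccc1)c1ccc([C@H]2Oc3cc(OCc4ccccc4)ccc3[C@@H](c3c(OCc4ccccc4)cc(OCc4ccccc4)c4c3O[C@H](c3ccc(OCc5ccccc5)c(OCc5ccccc5)c3)[C@@H](O)C4)[C@@H]2O)cc1 | intermediate
19 | bis-3-ketone of 18, upper unit (2R,4S), lower unit (2R) | O(Cc1ccccc1)c1ccc([C@H]2Oc3cc(OCc4ccccc4)ccc3[C@@H](c3c(OCc4ccccc4)cc(OCc4ccccc4)c4c3O[C@H](c3ccc(OCc5ccccc5)c(OCc5ccccc5)c3)C(=O)C4)C2=O)cc1 | intermediate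
20 | hexa-O-benzyl derivative of the target, upper unit (2R,3R,4S), lower unit (2R,3R) | O(Cc1ccccc1)c1ccc([C@H]2Oc3cc(OCc4ccccc4)ccc3[C@@H](c3c(OCc4ccccc4)cc(OCc4ccccc4)c4c3O[C@H](c3ccc(OCc5ccccc5)c(OCc5ccccc5)c3)[C@H](O)C4)[C@H]2O)cc1 | intermediate
21 | (2R,3R,4S)-2-(4-hydroxyphenyl)-4-[(2R,3R)-2-(3,4-dihydroxyphenyl)-3,5,7-trihydroxychroman-8-yl]chroman-3,7-diol | Oc1ccc([C@H]2Oc3cc(O)ccc3[C@@H](c3c(O)cc(O)c4c3O[C@H](c3ccc(O)c(O)c3)[C@H](O)C4)[C@H]2O)cc1 | target

**Step count:** 13 steps in total. Longest linear sequence: 9 steps (steps 1–5, then 10–13).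

**Steps most likely to fail**

Step 5 (key step). The phenonium ion may be opened by water at the primary carbon (return to 7). It may instead collapse by 1,2-hydride shift and proton loss to an aromatic 3-methylbenzofuran. The sulfonate may also return to C3, after which the ring oxygen takes part and the pyran ring is not formed cleanly. The fallback gives up the ring expansion and uses established flavonoid chemistry. It sets out from flavanone 4, which is reduced with NaBH4 to the 2,4-cis alcohol (2S,4S)-5,7-bis(benzyloxy)-2-[3,4-bis(benzyloxy)phenyl]chroman-4-ol F1. Dehydration with MsCl and Et3N gives the flav-3-ene (2S)-5,7-bis(benzyloxy)-2-[3,4-bis(benzyloxy)phenyl]-2H-chromene F2, which is kept cold and in the dark. Hydroboration with BH3·THF anti to the 2-aryl group, with boron at C3, and oxidation with NaOH/H2O2 should place the 3-OH trans, and the sequence comes back to the route at 9.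

Step 3. The 2-aryl group may shift to C3 in place of the benzo carbon C4a (isoflavone formation). The enol ether may simply be dehydrogenated to the flavone. The iodine electrophile may also attack the polyalkoxy arenes. The fallback reaches the same ester by a Wolff ring contraction and sets out from 4. Trifluoroacetylation of the lithium enolate (LiN(SiMe3)2, CF3CO2CH2CF3, −78 °C, kept cold so that the enolate does not open the ring) gives (2S)-5,7-bis(benzyloxy)-2-[3,4-bis(benzyloxy)phenyl]-3-(trifluoroacetyl)chroman-4-one F3. Diazo transfer with MsN3 and Et3N gives (2R)-5,7-bis(benzyloxy)-2-[3,4-bis(benzyloxy)phenyl]-3-diazochroman-4-one F4 (C2 spatially unchanged). Irradiation of F4 in MeOH triggers the Wolff rearrangement, in which C4a migrates to the carbene carbon and methanol adds to the ketene. The 3-epimer is separated without base, so that the 2-aryloxy ester cannot open by β-elimination, and the sequence comes back to the route at 6.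

Step 10. The C4 cation may attack C6 instead of C8 of 9. It may be attacked on the face syn to the 3-OH (poor facial selectivity, 3,4-cis bond). It may also react with a second molecule of electrophile or product (oligomerisation). The fallback changes the control element to neighbouring-group participation and sets out from 17. Acetylation (Ac2O, pyridine, DMAP) gives the 3,4-di-O-acetate of 17, 7-(benzyloxy)-2-[4-(benzyloxy)phenyl]chromane-3,4-diyl diacetate F5. With TMSOTf the 4-acetate leaves with participation of the 3-acetoxy group (cis-fused acetoxonium ion on the face of the 3-oxygen), so 9 should enter only trans. The resulting dimer, the upper-unit 3-O-acetate of 18 F6, is deacetylated with K2CO3 in MeOH, and the sequence comes back to the route at 18.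

**Further compounds**

F1 | step 5 | (2S,4S)-5,7-bis(benzyloxy)-2-[3,4-bis(benzyloxy)phenyl]chroman-4-ol | c1(OCc2ccccc2)cc(OCc2ccccc2)c2c(c1)O[C@H](c1ccc(OCc3ccccc3)c(OCc3ccccc3)c1)C[C@@H]2O
F2 | step 5 | (2S)-5,7-bis(benzyloxy)-2-[3,4-bis(benzyloxy)phenyl]-2H-chromene | c1(OCc2ccccc2)cc(OCc2ccccc2)c2c(c1)O[C@H](c1ccc(OCc3ccccc3)c(OCc3ccccc3)c1)C=C2
F3 | step 3 | (2S)-5,7-bis(benzyloxy)-2-[3,4-bis(benzyloxy)phenyl]-3-(trifluoroacetyl)chroman-4-one (C3 enolisable) | c1(OCc2ccccc2)cc(OCc2ccccc2)c2c(c1)O[C@H](c1ccc(OCc3ccccc3)c(OCc3ccccc3)c1)C(C(=O)C(F)(F)F)C2=O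
F4 | step 3 | (2R)-5,7-bis(benzyloxy)-2-[3,4-bis(benzyloxy)phenyl]-3-diazochroman-4-one | c1(OCc2ccccc2)cc(OCc2ccccc2)c2c(c1)O[C@H](c1ccc(OCc3ccccc3)c(OCc3ccccc3)c1)C(=[N+]=[N-])C2=O
F5 | step 10 | 3,4-di-O-acetate of 17 (2,3-trans-3,4-trans) | c1(OCc2ccccc2)ccc2c(c1)O[C@H](c1ccc(OCc3ccccc3)cc1)[C@@H](OC(C)=O)[C@@H]2OC(C)=O
F6 | step 10 | upper-unit 3-O-acetate of 18 | O(Cc1ccccc1)c1ccc([C@H]2Oc3cc(OCc4ccccc4)ccc3[C@@H](c3c(OCc4ccccc4)cc(OCc4ccccc4)c4c3O[C@H](c3ccc(OCc5ccccc5)c(OCc5ccccc5)c3)[C@@H](O)C4)[C@@H]2OC(C)=O)cc1
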